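## The problem

Target 22 is a 3-deoxyflavan (rings A, C and B) joined by one bond from its C4 to C8 of ring D of an epigallocatechin 3-O-gallate unit (rings D, F and E, galloyl ester on C3 of ring F). The linking carbon is a diarylmethine whose two aryl partners each carry two ortho oxygens. The bond is therefore crowded and, like any interflavan bond, can be reopened by acid through ipso protonation of ring D. There are four stereocentres: C2 and C3 of ring F (2R,3R, cis) and C2 (S) and C4 (R) of ring C, which are trans. The ring F pair lies beyond ring D and cannot be relied on to control C4, and ring C has no 3-oxygen to direct an incoming group, so C4 needs an external source of chirality. Once C4 is set it can steer C2 across the ring. Twelve phenols (two pyrogallol rings and a catechol among them) oxidise in air and base, the gallate ester does not survive organometallic reagents, and C2 of ring F epimerises in base when the phenols are free. The phenols must therefore stay masked to the end and the ester must come late. The enabling feature is that C4 is bonded to C4a of phloroglucinol ring A, whose neighbour C8a carries O1. The atoms O1, C8a, C4a and C4 form a latent ortho-quinone methide, stabilised by the C5 and C7 oxygens and the ring D aryl group, so C2 and C3 can arrive together as a two-carbon partner.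

## Retrosynthesis

**22 from 21.** The twelve benzyl–oxygen bonds are cut last, leading back to dodeca-O-benzyl ether 21. Benzyl is preferred to methyl or silyl because all twelve ethers leave in one neutral hydrogenolysis that spares the ester and the diarylmethine, and because benzyl ethers tolerate every reagent used earlier. The forward step must remove twelve ethers without opening the benzylic O1–C2 bonds of rings C and F.

**21 from 19 and 20, and 19 from 18.** The acyl–oxygen bond of the gallate is cut to give alcohol 19 and commercial 3,4,5-tris(benzyloxy)benzoic acid 20. The ester is introduced here because the C4–C8 bond is to be made with an aryllithium, which an ester would not survive. A silyl ether (18) stands in for it until then, at a cost of two simple steps. The forward acylation has to reach an axial secondary hydroxyl next to a crowded ring D.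

**18 from 13 and 14.** The bond between C2 of ring C and ring B is cut. This leads to oxocarbenium ion 17 and arylzinc bromide 16, made through aryllithium 15 from commercial bromide 14; ion 17 is the ionised form of 2-ethoxychroman 13. This cut is preferred to cutting O1–C2, which would reopen ring C and need a separate control element for C2. Here the C4 aryl group, pushed pseudoaxial by the C5 benzyloxy group, shields one face of 17. Precursor 13 lacks ring B and one stereocentre. The forward step must ionise the exocyclic C–O bond, deliver the aryl group trans to C4 and leave the C4–C8 bond intact.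

**13 from 10 and 11.** C3–C4 and O1–C2 are cut together, which opens ring C to ortho-quinone methide 12 and ethyl vinyl ether 11; 12 is the dehydrated form of diaryl carbinol 10. The neighbouring cut, C4–C8 by Friedel–Crafts capture of a flavan-4-yl cation, would need the whole upper flavan with C2 already set. It would fix C4 only relative to C2, without a 3-substituent to help, and would face C6 versus C8 regiochemistry. The [4+2] cut instead removes a ring and a stereocentre at once and leaves a carbinol whose configuration is irrelevant. The forward reaction must form the quinone methide on ring A only and choose one face of the methide carbon under catalyst control.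

**10 from 9, and 9 from 4 and 7.** The C4–C8 bond is cut between ring D and the carbinol carbon, giving aryllithium 8 (from bromide 4) and aldehyde 7. The ring A phenol is carried as an allyl ether in 9 and released under neutral conditions to give 10. Bromine–lithium exchange fixes the C8 regiochemistry beforehand, which an acid-mediated hydroxyalkylation of ring D could not guarantee. The forward addition joins two di-ortho-substituted partners and must outrun protonation of 8.

**4 from 3, 2 and 1.** The C8–Br, O–Si and five O–benzyl bonds are removed in turn, back to commercial (−)-epigallocatechin 1. Ring F and both its stereocentres are taken from the chiral pool. The forward steps need phenol-selective benzylation and C8-selective bromination.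

**7 from 6 and 5.** The allyl and two benzyl ethers are removed, back to commercial 2,4,6-trihydroxybenzaldehyde 5. The hydrogen bond between one ortho hydroxyl and the aldehyde distinguishes the three phenols, so no protecting-group exchange is needed.

## Roads not taken

**Alternative 1:** Hidden symmetry at C4. The cut is O1–C8a of ring C. The precursor, alcohol A1, carries two identical 2-bromo-4,6-bis(benzyloxy)phenyl groups on the future C4. With CuI and a chiral diamine ligand the C2 alkoxide would be arylated by one of the two diastereotopic bromoarenes (Ullmann-type C–O coupling), closing ring C and fixing C4 in bromo flavan A2.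
- Merits: no acid-labile intermediate is involved, and the carbinol centre of A1 can be set by a reliable asymmetric ketone reduction.
- Weak points: both bromoarenes are di-ortho-substituted, so the coupling is hindered, and the ligand must select the aryl group that gives the trans product against the substrate's own preference. Above all, A2 contains nothing of ring F. The remaining bromoarene would have to be turned into ring D with O1, C4, C3, C2 and ring E, including two more stereocentres, over many steps.
- Comparison: Alternative 1 is better at C2, which it sets with a well-understood reduction and without a Lewis acid. The chosen plan sets against this that ring F comes complete from 1 and that only four steps follow the key step.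

**Alternative 2:** Ring F built last. The cut is O1–C2 of ring F. Under mild acid the ring D phenol of cis-epoxide A3 would open the benzylic epoxide carbon in a 6-endo SN2 reaction with inversion, giving A4, which is identical with 19.
- Merits: phenol opening of aryl epoxides is an established way to make flavan-3-ols, and the endgame is the same as in the chosen plan.
- Weak points: A3 needs the entire upper flavan with C2 and C4 already set, which this alternative does not address. It also needs a cis-selective asymmetric epoxidation next to a crowded arene. The 3,4,5-tris(benzyloxy)phenyl group stabilises a benzylic cation, so an SN1 pathway can leak to the 2,3-trans isomer. The route discards the chiral pool and would be the longest of the four.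
- Comparison: Alternative 2 is better in one respect: it avoids arylation at an acetal carbon, where the chosen plan relies on 1,3-induction. The chosen plan sets against this that both ring F centres are bought, not made.

**Alternative 3:** Prins–Friedel–Crafts cascade. The cuts are C2–C3 and C4–C8. Ionisation of mixed acetal A5 with TMSOTf or a confined chiral Brønsted acid would give an aryl oxocarbenium ion. The ortho vinyl group closes ring C by forming C2–C3, and the resulting flavan-4-yl cation is captured by C8 of octa-O-benzyl gallate A6, giving A7, which is identical with 21.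
- Merits: this is the most convergent plan. A6 is one benzylation away from the commercial natural gallate, the ester is never removed, and only hydrogenolysis follows. It is several steps shorter than the chosen route.
- Weak points: one intermolecular event must deliver the absolute configuration at C2, the 2,4-trans relationship and C8 over C6 regiochemistry on a hindered nucleophile. The enantioselective version has no close model, and without it the racemic upper unit gives diastereomers of a very large molecule. A5 is also a labile aryl alkyl acetal.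
- Comparison: Alternative 3 is clearly better in step count. The chosen plan sets against this that each selectivity is handled in a separate step with its own control element: bromine for C8, the catalyst for C4, and C4 for C2.

Key step: step 8

Assumption: the acid of step 8, and the auxiliary of its fallback, is used as whichever antipode gives 4R; the sense of induction is to be checked on the first adduct, and both antipodes of each are equally available.

## Route

Step 1
Reactants: 1 (−)-epigallocatechin
Product: 2 5,7,3',4',5'-penta-O-benzyl-(−)-epigallocatechin, i.e. (2R,3R)-5,7-bis(benzyloxy)-2-[3,4,5-tris(benzyloxy)phenyl]chroman-3-ol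
Conditions: BnBr (5.5 equiv.), K2CO3, degassed DMF, 0 °C → rt, argon
Reagents that add atoms: benzyl bromide, BrCc1ccccc1
Why: Williamson etherification; K2CO3 deprotonates only the five phenols, so the secondary 3-hydroxyl should stay free, and mild base at room temperature under argon should avoid C2 epimerisation and pyrogallol oxidation; no stereocentre is touched.

Step 2
Reactants: 2 penta-O-benzyl-epigallocatechin
Product: 3 (2R,3R)-5,7-bis(benzyloxy)-3-(tert-butyldimethylsilyloxy)-2-[3,4,5-tris(benzyloxy)phenyl]chroman
Conditions: TBSCl, imidazole, DMF, rt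
Reagents that add atoms: tert-butyldimethylsilyl chloride, CC(C)(C)[Si](C)(C)Cl
Why: Standard silylation of a secondary alcohol; the silyl ether tolerates tert-butyllithium, weak acid and brief BF3 exposure at low temperature, and leaves with fluoride.

Step 3
Reactants: 3 silyl ether
Product: 4 (2R,3R)-5,7-bis(benzyloxy)-8-bromo-3-(tert-butyldimethylsilyloxy)-2-[3,4,5-tris(benzyloxy)phenyl]chroman
Conditions: NBS, CH2Cl2, −40 → 0 °C
Reagents that add atoms: N-bromosuccinimide, O=C1CCC(=O)N1Br
Why: Electrophilic aromatic bromination; ring D, with three oxygen donors, is the most nucleophilic ring, and C8 is the position known to react first in 5,7-di-O-benzyl flavan-3-ol ethers.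

Step 4
Reactants: 5 2,4,6-trihydroxybenzaldehyde
Product: 6 4,6-bis(benzyloxy)-2-hydroxybenzaldehyde
Conditions: BnBr (2.05 equiv.), K2CO3, DMF, rt
Reagents that add atoms: benzyl bromide, BrCc1ccccc1
Why: Williamson etherification with two equivalents; the para hydroxyl and one ortho hydroxyl react, while the remaining ortho hydroxyl is held in a hydrogen bond to the aldehyde and is the least nucleophilic.

Step 5
Reactants: 6 4,6-bis(benzyloxy)-2-hydroxybenzaldehyde
Product: 7 2-(allyloxy)-4,6-bis(benzyloxy)benzaldehyde
Conditions: allyl bromide, K2CO3, DMF, 50 °C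
Reagents that add atoms: allyl bromide, C=CCBr
Why: Williamson allylation of the chelated phenol under slightly more forcing conditions; allyl is inert to aryllithium reagents and can be removed later without acid.

Step 6
Reactants: 4 8-bromo flavan; 7 2-(allyloxy)-4,6-bis(benzyloxy)benzaldehyde
Product: 9 (2R,3R)-8-{[2-(allyloxy)-4,6-bis(benzyloxy)phenyl](hydroxy)methyl}-5,7-bis(benzyloxy)-3-(tert-butyldimethylsilyloxy)-2-[3,4,5-tris(benzyloxy)phenyl]chroman as both carbinol epimers, via C8 aryllithium 8 (not isolated)
Conditions: t-BuLi (2 equiv.), THF, −78 °C; then 7, −78 → −40 °C; H2O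
Reagents that add atoms: none
Why: Bromine–lithium exchange followed by 1,2-addition of the aryllithium to the aldehyde, a sequence known for 8-bromo flavan-3-ol silyl ethers; the new carbinol centre forms unselectively, which is harmless because it becomes sp2 in step 8.

Step 7
Reactants: 9 allyl-protected carbinol
Product: 10 (2R,3R)-8-{[4,6-bis(benzyloxy)-2-hydroxyphenyl](hydroxy)methyl}-5,7-bis(benzyloxy)-3-(tert-butyldimethylsilyloxy)-2-[3,4,5-tris(benzyloxy)phenyl]chroman as both carbinol epimers
Conditions: Pd(PPh3)4 (5 mol%), morpholine, THF, rt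
Reagents that add atoms: none
Why: Tsuji–Trost deallylation; zerovalent palladium ionises the aryl allyl ether and morpholine traps the allyl fragment, so the phenol is freed under neutral to basic conditions that should not ionise the acid-labile diaryl carbinol (10 is best used without chromatography on acidic silica).

Step 8
Reactants: 10 phenol carbinol; 11 ethyl vinyl ether
Product: 13 (2R,3R)-8-[(4R)-5,7-bis(benzyloxy)-2-ethoxychroman-4-yl]-5,7-bis(benzyloxy)-3-(tert-butyldimethylsilyloxy)-2-[3,4,5-tris(benzyloxy)phenyl]chroman as both acetal epimers at C2 of ring C, via ring A ortho-quinone methide 12 (not isolated)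
Conditions: 3,3'-bis(2,4,6-triisopropylphenyl)-1,1'-binaphthyl-2,2'-diyl hydrogen phosphate (10 mol%, enantiomer selected for the 4R adduct), 11 (5 equiv.), 5 Å MS, toluene, −40 → 0 °C
Reagents that add atoms: none
Why: The phosphoric acid protonates the carbinol hydroxyl of 10, and loss of water, driven by two trialkoxyaryl donors, gives ortho-quinone methide 12, whose carbonyl oxygen stays hydrogen-bonded to the catalyst. Ethyl vinyl ether then adds in an inverse-electron-demand oxa-[4+2] cycloaddition in which its nucleophilic CH2 terminus bonds to the methide carbon (C3–C4) slightly ahead of O1–C2, so the polarisation of both partners fixes the 2-ethoxy regiochemistry. The closest known reaction type is the chiral phosphoric acid catalysed [4+2] cycloaddition of ortho-quinone methides, generated in situ from ortho-hydroxybenzhydryl alcohols, with enol ethers, enecarbamates and vinyl sulfides to give 4-aryl-2-heteroatom-substituted chromans. Ring C is closed by intermolecular cycloaddition, four ring atoms (O1, C8a, C4a, C4) coming from 12 and two (C2, C3) from 11. C4 is controlled by the catalyst: the bound phosphate and its 2,4,6-triisopropylphenyl walls should leave one face of the methide carbon open, whereas the acetal carbon C2 forms as a mixture that does not matter because it is ionised in step 9. The step needs quinone methide formation on ring A only, which is secured because the sole free phenol of 10 is ortho to the carbinol and ring D is fully alkylated. It also needs face selectivity over any bias from the remote ring F centres, which is secured by catalyst control with either antipode of the acid to hand.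

Step 9
Reactants: 13 2-ethoxychroman; 14 4-bromo-1,2-bis(benzyloxy)benzene
Product: 18 (2R,3R)-8-{(2S,4R)-5,7-bis(benzyloxy)-2-[3,4-bis(benzyloxy)phenyl]chroman-4-yl}-5,7-bis(benzyloxy)-3-(tert-butyldimethylsilyloxy)-2-[3,4,5-tris(benzyloxy)phenyl]chroman, via 3,4-bis(benzyloxy)phenyllithium 15 (not isolated), via 3,4-bis(benzyloxy)phenylzinc bromide 16 (not isolated), via chroman-2-yl oxocarbenium ion 17 (not isolated)
Conditions: 14, n-BuLi, THF, −78 °C; ZnBr2, −78 → 0 °C; then 13, BF3·OEt2, CH2Cl2, −78 → −20 °C
Reagents that add atoms: none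
Why: Lewis acid ionisation of the cyclic acetal gives an oxocarbenium ion that is captured by the arylzinc reagent, the reaction type known from the substitution of 2-sulfonyl and 2-halo cyclic ethers by arylzinc halides. The C4 aryl group sits pseudoaxial to avoid the C5 benzyloxy group and shields the syn face of the flattened ion, so the aryl group should enter anti and set C2 as S (2,4-trans).

Step 10
Reactants: 18 silyl ether
Product: 19 (2R,3R)-8-{(2S,4R)-5,7-bis(benzyloxy)-2-[3,4-bis(benzyloxy)phenyl]chroman-4-yl}-5,7-bis(benzyloxy)-2-[3,4,5-tris(benzyloxy)phenyl]chroman-3-ol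
Conditions: Bu4NF, THF, rt
Reagents that add atoms: none
Why: Fluoride-mediated desilylation; the molecule carries no ester or free phenol at this stage, so the basic alkoxide cannot trigger acyl migration or C2 epimerisation.

Step 11
Reactants: 19 alcohol; 20 3,4,5-tris(benzyloxy)benzoic acid
Product: 21 (2R,3R)-8-{(2S,4R)-5,7-bis(benzyloxy)-2-[3,4-bis(benzyloxy)phenyl]chroman-4-yl}-5,7-bis(benzyloxy)-2-[3,4,5-tris(benzyloxy)phenyl]chroman-3-yl 3,4,5-tris(benzyloxy)benzoate
Conditions: DCC, DMAP, CH2Cl2, rt
Reagents that add atoms: none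
Why: Steglich esterification, the usual way to galloylate the axial 3-hydroxyl of benzylated epi-series flavan-3-ols and their 8-substituted dimers; the carbinol C–O bond is not broken, so C3 keeps its configuration.

Step 12
Reactants: 21 dodeca-O-benzyl ether
Product: 22 (2R,3R)-8-[(2S,4R)-2-(3,4-dihydroxyphenyl)-5,7-dihydroxychroman-4-yl]-5,7-dihydroxy-2-(3,4,5-trihydroxyphenyl)chroman-3-yl 3,4,5-trihydroxybenzoate
Conditions: H2 (1 atm), Pd(OH)2 on carbon, THF/MeOH, rt
Reagents that add atoms: none
Why: Catalytic hydrogenolysis of twelve aryl benzyl ethers, as practised for benzylated procyanidin gallates; at atmospheric pressure and short reaction time the ester, the diarylmethine and the O1–C2 bonds of rings C and F should remain, and no stereocentre is affected.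

## Compound list

1 | (−)-epigallocatechin, (2R,3R)-2-(3,4,5-trihydroxyphenyl)chroman-3,5,7-triol | O[C@@H]1Cc2c(O)cc(O)cc2O[C@@H]1c1cc(O)c(O)c(O)c1 | starting material
2 | (2R,3R)-5,7-bis(benzyloxy)-2-[3,4,5-tris(benzyloxy)phenyl]chroman-3-ol | O[C@@H]1Cc2c(OCc3ccccc3)cc(OCc3ccccc3)cc2O[C@@H]1c1cc(OCc2ccccc2)c(OCc2ccccc2)c(OCc2ccccc2)c1 | intermediate
3 | (2R,3R)-5,7-bis(benzyloxy)-3-(tert-butyldimethylsilyloxy)-2-[3,4,5-tris(benzyloxy)phenyl]chroman | CC(C)(C)[Si](C)(C)O[C@@H]1Cc2c(OCc3ccccc3)cc(OCc3ccccc3)cc2O[C@@H]1c1cc(OCc2ccccc2)c(OCc2ccccc2)c(OCc2ccccc2)c1 | intermediate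
4 | (2R,3R)-5,7-bis(benzyloxy)-8-bromo-3-(tert-butyldimethylsilyloxy)-2-[3,4,5-tris(benzyloxy)phenyl]chroman | CC(C)(C)[Si](C)(C)O[C@@H]1Cc2c(OCc3ccccc3)cc(OCc3ccccc3)c(Br)c2O[C@@H]1c1cc(OCc2ccccc2)c(OCc2ccccc2)c(OCc2ccccc2)c1 | intermediate
5 | 2,4,6-trihydroxybenzaldehyde | O=Cc1c(O)cc(O)cc1O | starting material
6 | 4,6-bis(benzyloxy)-2-hydroxybenzaldehyde | O=Cc1c(O)cc(OCc2ccccc2)cc1OCc1ccccc1 | intermediate
7 | 2-(allyloxy)-4,6-bis(benzyloxy)benzaldehyde | O=Cc1c(OCC=C)cc(OCc2ccccc2)cc1OCc1ccccc1 | intermediate
8 | (2R,3R)-5,7-bis(benzyloxy)-3-(tert-butyldimethylsilyloxy)-2-[3,4,5-tris(benzyloxy)phenyl]chroman-8-yllithium (formed in the flask) | CC(C)(C)[Si](C)(C)O[C@@H]1Cc2c(OCc3ccccc3)cc(OCc3ccccc3)c([Li])c2O[C@@H]1c1cc(OCc2ccccc2)c(OCc2ccccc2)c(OCc2ccccc2)c1 | intermediate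
9 | (2R,3R)-8-{[2-(allyloxy)-4,6-bis(benzyloxy)phenyl](hydroxy)methyl}-5,7-bis(benzyloxy)-3-(tert-butyldimethylsilyloxy)-2-[3,4,5-tris(benzyloxy)phenyl]chroman, both carbinol epimers | CC(C)(C)[Si](C)(C)O[C@@H]1Cc2c(OCc3ccccc3)cc(OCc3ccccc3)c(C(O)c3c(OCC=C)cc(OCc4ccccc4)cc3OCc3ccccc3)c2O[C@@H]1c1cc(OCc2ccccc2)c(OCc2ccccc2)c(OCc2ccccc2)c1 | intermediate
10 | (2R,3R)-8-{[4,6-bis(benzyloxy)-2-hydroxyphenyl](hydroxy)methyl}-5,7-bis(benzyloxy)-3-(tert-butyldimethylsilyloxy)-2-[3,4,5-tris(benzyloxy)phenyl]chroman, both carbinol epimers | CC(C)(C)[Si](C)(C)O[C@@H]1Cc2c(OCc3ccccc3)cc(OCc3ccccc3)c(C(O)c3c(O)cc(OCc4ccccc4)cc3OCc3ccccc3)c2O[C@@H]1c1cc(OCc2ccccc2)c(OCc2ccccc2)c(OCc2ccccc2)c1 | intermediate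
11 | ethyl vinyl ether | C=COCC | starting material
12 | 3,5-bis(benzyloxy)-6-{[(2R,3R)-5,7-bis(benzyloxy)-3-(tert-butyldimethylsilyloxy)-2-[3,4,5-tris(benzyloxy)phenyl]chroman-8-yl]methylidene}cyclohexa-2,4-dien-1-one, methide geometry not defined (formed in the flask) | CC(C)(C)[Si](C)(C)O[C@@H]1Cc2c(OCc3ccccc3)cc(OCc3ccccc3)c(C=C3C(=O)C=C(OCc4ccccc4)C=C3OCc3ccccc3)c2O[C@@H]1c1cc(OCc2ccccc2)c(OCc2ccccc2)c(OCc2ccccc2)c1 | intermediate
13 | (2R,3R)-8-[(4R)-5,7-bis(benzyloxy)-2-ethoxychroman-4-yl]-5,7-bis(benzyloxy)-3-(tert-butyldimethylsilyloxy)-2-[3,4,5-tris(benzyloxy)phenyl]chroman, both acetal epimers | CC(C)(C)[Si](C)(C)O[C@@H]1Cc2c(OCc3ccccc3)cc(OCc3ccccc3)c([C@@H]3CC(OCC)Oc4cc(OCc5ccccc5)cc(OCc5ccccc5)c43)c2O[C@@H]1c1cc(OCc2ccccc2)c(OCc2ccccc2)c(OCc2ccccc2)c1 | intermediate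
14 | 4-bromo-1,2-bis(benzyloxy)benzene | Brc1ccc(OCc2ccccc2)c(OCc2ccccc2)c1 | starting material
15 | 3,4-bis(benzyloxy)phenyllithium (formed in the flask) | [Li]c1ccc(OCc2ccccc2)c(OCc2ccccc2)c1 | intermediate
16 | 3,4-bis(benzyloxy)phenylzinc bromide (formed in the flask) | Br[Zn]c1ccc(OCc2ccccc2)c(OCc2ccccc2)c1 | intermediate
17 | (4S)-4-aryl-5,7-bis(benzyloxy)-3,4-dihydro-1-benzopyrylium ion (O1=C2 oxocarbenium ion of 13; aryl = the protected epigallocatechin-8-yl group; formed in the flask) | CC(C)(C)[Si](C)(C)O[C@@H]1Cc2c(OCc3ccccc3)cc(OCc3ccccc3)c([C@@H]3CC=[O+]c4cc(OCc5ccccc5)cc(OCc5ccccc5)c43)c2O[C@@H]1c1cc(OCc2ccccc2)c(OCc2ccccc2)c(OCc2ccccc2)c1 | intermediate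
18 | (2R,3R)-8-{(2S,4R)-5,7-bis(benzyloxy)-2-[3,4-bis(benzyloxy)phenyl]chroman-4-yl}-5,7-bis(benzyloxy)-3-(tert-butyldimethylsilyloxy)-2-[3,4,5-tris(benzyloxy)phenyl]chroman | CC(C)(C)[Si](C)(C)O[C@@H]1Cc2c(OCc3ccccc3)cc(OCc3ccccc3)c([C@@H]3C[C@@H](c4ccc(OCc5ccccc5)c(OCc5ccccc5)c4)Oc4cc(OCc5ccccc5)cc(OCc5ccccc5)c43)c2O[C@@H]1c1cc(OCc2ccccc2)c(OCc2ccccc2)c(OCc2ccccc2)c1 | intermediate
19 | (2R,3R)-8-{(2S,4R)-5,7-bis(benzyloxy)-2-[3,4-bis(benzyloxy)phenyl]chroman-4-yl}-5,7-bis(benzyloxy)-2-[3,4,5-tris(benzyloxy)phenyl]chroman-3-ol | O[C@@H]1Cc2c(OCc3ccccc3)cc(OCc3ccccc3)c([C@@H]3C[C@@H](c4ccc(OCc5ccccc5)c(OCc5ccccc5)c4)Oc4cc(OCc5ccccc5)cc(OCc5ccccc5)c43)c2O[C@@H]1c1cc(OCc2ccccc2)c(OCc2ccccc2)c(OCc2ccccc2)c1 | intermediate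
20 | 3,4,5-tris(benzyloxy)benzoic acid | OC(=O)c1cc(OCc2ccccc2)c(OCc2ccccc2)c(OCc2ccccc2)c1 | starting material
21 | (2R,3R)-8-{(2S,4R)-5,7-bis(benzyloxy)-2-[3,4-bis(benzyloxy)phenyl]chroman-4-yl}-5,7-bis(benzyloxy)-2-[3,4,5-tris(benzyloxy)phenyl]chroman-3-yl 3,4,5-tris(benzyloxy)benzoate | O=C(O[C@@H]1Cc2c(OCc3ccccc3)cc(OCc3ccccc3)c([C@@H]3C[C@@H](c4ccc(OCc5ccccc5)c(OCc5ccccc5)c4)Oc4cc(OCc5ccccc5)cc(OCc5ccccc5)c43)c2O[C@@H]1c1cc(OCc2ccccc2)c(OCc2ccccc2)c(OCc2ccccc2)c1)c1cc(OCc2ccccc2)c(OCc2ccccc2)c(OCc2ccccc2)c1 | intermediate
22 | (2R,3R)-8-[(2S,4R)-2-(3,4-dihydroxyphenyl)-5,7-dihydroxychroman-4-yl]-5,7-dihydroxy-2-(3,4,5-trihydroxyphenyl)chroman-3-yl 3,4,5-trihydroxybenzoate | O=C(O[C@@H]1Cc2c(O)cc(O)c([C@@H]3C[C@@H](c4ccc(O)c(O)c4)Oc4cc(O)cc(O)c43)c2O[C@@H]1c1cc(O)c(O)c(O)c1)c1cc(O)c(O)c(O)c1 | target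

## Step count and least certain steps

Total: 12 steps. Longest linear sequence: 10 steps (from 1 through steps 1, 2, 3, 6, 7, 8, 9, 10, 11 and 12).

**Step 8 (key step).** The most likely failure is insufficient face discrimination at C4. The vinyl ether has no hydrogen-bond donor to anchor it to the phosphoryl oxygen, the ring D aryl group on the methide carbon is di-ortho-substituted and twisted out of plane, and ring F adds a bias of its own. A second failure mode is slow cycloaddition of a strongly donor-stabilised, hindered quinone methide, which gives the acid time to consume the vinyl ether by hydration and acetal formation. Fallback: stereocontrol is moved from the catalyst to an auxiliary on the dienophile. Commercial trans-2-phenylcyclohexanol of the enantiomeric series that gives the 4R chroman is converted into trans-2-phenylcyclohexyl vinyl ether F1 by transvinylation with vinyl acetate ([Ir(cod)Cl]2, Na2CO3, toluene, 100 °C). Carbinol 10 is then ionised with an achiral acid (diphenyl phosphate, CH2Cl2, low temperature) in the presence of F1, giving (2R,3R)-8-[(4R)-5,7-bis(benzyloxy)-2-(trans-2-phenylcyclohexyloxy)chroman-4-yl]-5,7-bis(benzyloxy)-3-(tert-butyldimethylsilyloxy)-2-[3,4,5-tris(benzyloxy)phenyl]chroman F2 by the known auxiliary-controlled cycloaddition of ortho-quinone methides with chiral enol ethers. F2 is ionised and arylated under the conditions of step 9, which returns the route to 18 and releases the auxiliary alcohol.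

**Step 9.** The most likely failure is unproductive ionisation: cleavage of the endocyclic C–O bond to a ring-opened phenol, elimination to the 4H-chromene, or slow capture by a weakly nucleophilic arylzinc halide when THF ties up BF3. Prolonged Lewis acid exposure could then start to reopen the C4–C8 bond. The trans selectivity also rests on 1,3-induction alone. Fallback: acetal 13 is first converted with benzenesulfinic acid and CaCl2 in CH2Cl2 into (2R,3R)-8-[(4R)-5,7-bis(benzyloxy)-2-(phenylsulfonyl)chroman-4-yl]-5,7-bis(benzyloxy)-3-(tert-butyldimethylsilyloxy)-2-[3,4,5-tris(benzyloxy)phenyl]chroman F3. This sulfone ionises under ZnBr2 alone and is substituted by arylzinc bromide 16 in THF at room temperature, the known reaction of 2-sulfonyl cyclic ethers with arylzinc reagents. It rejoins the route at 18 through the same oxocarbenium ion, so the stereochemical argument is unchanged.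

**Step 6.** The most likely failure is protonation of the hindered aryllithium 8 before it adds to the di-ortho-substituted, electron-rich aldehyde 7, which returns debrominated 3. Fallback: the polarity is reversed. Bromide 4 is lithiated as before and quenched with the small electrophile DMF to give (2R,3R)-5,7-bis(benzyloxy)-3-(tert-butyldimethylsilyloxy)-2-[3,4,5-tris(benzyloxy)phenyl]chroman-8-carbaldehyde F4. F4 is then treated with the bromomagnesium phenoxide of commercial 3,5-bis(benzyloxy)phenol (EtMgBr, toluene, rt), whose magnesium chelate directs hydroxyalkylation to the ortho position; both ortho positions are equivalent. This gives 10 directly, so the route is rejoined at 10 and compound 9 and the allyl group are bypassed.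

**Step 12.** The most likely failure is incomplete removal of twelve benzyl ethers from a crowded molecule, set against hydrogenolytic opening of the benzylic O1–C2 bonds on longer exposure, with air oxidation of the pyrogallol rings during isolation. Fallback: non-reductive debenzylation of 21 with BCl3 and pentamethylbenzene as benzyl cation scavenger in CH2Cl2 at −78 °C, which leads from 21 straight to 22; no new compound arises (F0).

## Further compounds

F1 | step 8 | trans-2-phenylcyclohexyl vinyl ether (one enantiomer; the auxiliary is drawn without stereodescriptors here and in F2) | C=COC1CCCCC1c1ccccc1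
F2 | step 8 | (2R,3R)-8-[(4R)-5,7-bis(benzyloxy)-2-(trans-2-phenylcyclohexyloxy)chroman-4-yl]-5,7-bis(benzyloxy)-3-(tert-butyldimethylsilyloxy)-2-[3,4,5-tris(benzyloxy)phenyl]chroman, acetal centre not defined | CC(C)(C)[Si](C)(C)O[C@@H]1Cc2c(OCc3ccccc3)cc(OCc3ccccc3)c([C@@H]3CC(OC5CCCCC5c5ccccc5)Oc4cc(OCc5ccccc5)cc(OCc5ccccc5)c43)c2O[C@@H]1c1cc(OCc2ccccc2)c(OCc2ccccc2)c(OCc2ccccc2)c1
F3 | step 9 | (2R,3R)-8-[(4R)-5,7-bis(benzyloxy)-2-(phenylsulfonyl)chroman-4-yl]-5,7-bis(benzyloxy)-3-(tert-butyldimethylsilyloxy)-2-[3,4,5-tris(benzyloxy)phenyl]chroman, sulfone-bearing centre not defined | CC(C)(C)[Si](C)(C)O[C@@H]1Cc2c(OCc3ccccc3)cc(OCc3ccccc3)c([C@@H]3CC(S(=O)(=O)c5ccccc5)Oc4cc(OCc5ccccc5)cc(OCc5ccccc5)c43)c2O[C@@H]1c1cc(OCc2ccccc2)c(OCc2ccccc2)c(OCc2ccccc2)c1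
F4 | step 6 | (2R,3R)-5,7-bis(benzyloxy)-3-(tert-butyldimethylsilyloxy)-2-[3,4,5-tris(benzyloxy)phenyl]chroman-8-carbaldehyde | CC(C)(C)[Si](C)(C)O[C@@H]1Cc2c(OCc3ccccc3)cc(OCc3ccccc3)c(C=O)c2O[C@@H]1c1cc(OCc2ccccc2)c(OCc2ccccc2)c(OCc2ccccc2)c1
F0 | step 12 | none | none
A1 | alternative 1 | (S)-3,3-bis[2-bromo-4,6-bis(benzyloxy)phenyl]-1-[3,4-bis(benzyloxy)phenyl]propan-1-ol | O[C@@H](CC(c1c(Br)cc(OCc2ccccc2)cc1OCc1ccccc1)c1c(Br)cc(OCc2ccccc2)cc1OCc1ccccc1)c1ccc(OCc2ccccc2)c(OCc2ccccc2)c1
A2 | alternative 1 | (2S,4R)-5,7-bis(benzyloxy)-2-[3,4-bis(benzyloxy)phenyl]-4-[2-bromo-4,6-bis(benzyloxy)phenyl]chroman | Brc1cc(OCc6ccccc6)cc(OCc6ccccc6)c1[C@@H]3C[C@@H](c4ccc(OCc6ccccc6)c(OCc6ccccc6)c4)Oc4cc(OCc6ccccc6)cc(OCc6ccccc6)c43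
A3 | alternative 2 | (2S,4S)-5,7-bis(benzyloxy)-2-[3,4-bis(benzyloxy)phenyl]-4-{4,6-bis(benzyloxy)-2-hydroxy-3-[((2R,3S)-3-[3,4,5-tris(benzyloxy)phenyl]oxiran-2-yl)methyl]phenyl}chroman (cis-epoxide) | Oc1c(C[C@H]2O[C@H]2c2cc(OCc3ccccc3)c(OCc3ccccc3)c(OCc3ccccc3)c2)c(OCc2ccccc2)cc(OCc2ccccc2)c1[C@@H]1C[C@@H](c2ccc(OCc3ccccc3)c(OCc3ccccc3)c2)Oc2cc(OCc3ccccc3)cc(OCc3ccccc3)c21
A4 | alternative 2 | (2R,3R)-8-{(2S,4R)-5,7-bis(benzyloxy)-2-[3,4-bis(benzyloxy)phenyl]chroman-4-yl}-5,7-bis(benzyloxy)-2-[3,4,5-tris(benzyloxy)phenyl]chroman-3-ol (identical with 19) | O[C@@H]1Cc2c(OCc3ccccc3)cc(OCc3ccccc3)c([C@@H]3C[C@@H](c4ccc(OCc5ccccc5)c(OCc5ccccc5)c4)Oc4cc(OCc5ccccc5)cc(OCc5ccccc5)c43)c2O[C@@H]1c1cc(OCc2ccccc2)c(OCc2ccccc2)c(OCc2ccccc2)c1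
A5 | alternative 3 | 1,5-bis(benzyloxy)-3-{[3,4-bis(benzyloxy)phenyl](methoxy)methoxy}-2-vinylbenzene (mixed acetal, racemic) | COC(Oc1cc(OCc2ccccc2)cc(OCc2ccccc2)c1C=C)c1ccc(OCc2ccccc2)c(OCc2ccccc2)c1
A6 | alternative 3 | (2R,3R)-5,7-bis(benzyloxy)-2-[3,4,5-tris(benzyloxy)phenyl]chroman-3-yl 3,4,5-tris(benzyloxy)benzoate (octa-O-benzyl gallate) | O=C(O[C@@H]1Cc2c(OCc3ccccc3)cc(OCc3ccccc3)cc2O[C@@H]1c1cc(OCc2ccccc2)c(OCc2ccccc2)c(OCc2ccccc2)c1)c1cc(OCc2ccccc2)c(OCc2ccccc2)c(OCc2ccccc2)c1
A7 | alternative 3 | (2R,3R)-8-{(2S,4R)-5,7-bis(benzyloxy)-2-[3,4-bis(benzyloxy)phenyl]chroman-4-yl}-5,7-bis(benzyloxy)-2-[3,4,5-tris(benzyloxy)phenyl]chroman-3-yl 3,4,5-tris(benzyloxy)benzoate (identical with 21) | O=C(O[C@@H]1Cc2c(OCc3ccccc3)cc(OCc3ccccc3)c([C@@H]3C[C@@H](c4ccc(OCc5ccccc5)c(OCc5ccccc5)c4)Oc4cc(OCc5ccccc5)cc(OCc5ccccc5)c43)c2O[C@@H]1c1cc(OCc2ccccc2)c(OCc2ccccc2)c(OCc2ccccc2)c1)c1cc(OCc2ccccc2)c(OCc2ccccc2)c(OCc2ccccc2)c1
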